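C3–OH of the upper flavan is traced back to C3–Si after removal of the seven benzyl ethers. Ring C is then cut at O1–C2 and C3–C4 in one retro-[4+2], and last the C4–C8(D) bond is cut to an aryllithium and a salicylaldehyde.
Enabling feature: in ring C (O1, C2, C3, C4, C4a, C8a), C4 is benzylic to both ring A and ring D and lies ortho to the ring A oxygen. O1–C8a–C4a–C4 is therefore a masked ortho-quinone methide, and C2–C3 with its 4-oxyphenyl and oxygen substituents maps onto a (Z)-β-silylstyrene.
Forward order: rings D, E and F are bought as (−)-epicatechin, ring A is joined to C8(D) through the future C4, and ring C closes last in the step that also brings in ring B.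
Stereochemistry: C2(F) and C3(F) come from the chiral pool. C2/C3 cis comes from the Z alkene, C4 trans from an exo approach, and the absolute sense from a chiral phosphoric acid acting together with the epicatechin unit. C3–O replaces C3–Si with retention.
Key step: step 9

The enantiomer of the phosphoric acid used in step 9 is the one matched to the epicatechin unit; one comparison of the two commercial antipodes would settle this pairing.
Numbering: the upper flavan has rings A (fused arene), B (4-oxyphenyl) and C (pyran) with plain locants. The epicatechin unit has rings D (fused arene), E (catechol) and F (pyran), with locants written C8(D), C2(F), C3(F).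

Step 1
Reactants: 1 (−)-epicatechin
Product: 2 5,7,3',4'-tetra-O-benzyl-(−)-epicatechin
Conditions: BnBr (4.4 equiv), K2CO3, DMF, Ar, 0 °C to rt
Reagents that add atoms: benzyl bromide, BrCc1ccccc1
Why: Williamson ether synthesis in which carbonate ionises only the four phenols, so the secondary C3(F) alcohol stays free and the mild, oxygen-free medium leaves C2(F) and C3(F) as they are.

Step 2
Reactants: 2 5,7,3',4'-tetra-O-benzyl-(−)-epicatechin
Product: 3 3,5,7,3',4'-penta-O-benzyl-(−)-epicatechin
Conditions: NaH, BnBr, DMF, 0 °C to rt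
Reagents that add atoms: benzyl bromide, BrCc1ccccc1
Why: Williamson ether synthesis on the sodium alkoxide, safe for C2(F) because no free phenol is left that could open ring F under base.

Step 3
Reactants: 3 3,5,7,3',4'-penta-O-benzyl-(−)-epicatechin
Product: 4 8-bromo-3,5,7,3',4'-penta-O-benzyl-(−)-epicatechin
Conditions: NBS (1.0 equiv), CH2Cl2, −78 °C to 0 °C
Reagents that add atoms: N-bromosuccinimide, O=C1CCC(=O)N1Br
Why: Electrophilic aromatic bromination of the phloroglucinol-type ring D, the most electron-rich arene present, which in benzylated flavan-3-ols takes place at C8(D) since C6(D) is shielded by two flanking benzyloxy groups.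

Step 4
Reactants: 5 4-(benzyloxy)-2-hydroxybenzaldehyde
Product: 6 2-(allyloxy)-4-(benzyloxy)benzaldehyde
Conditions: allyl bromide, K2CO3, DMF, rt
Reagents that add atoms: allyl bromide, C=CCBr
Why: Williamson ether synthesis that masks the acidic phenol with a group that tolerates an aryllithium at −78 °C, cannot wander to the neighbouring alkoxide as a silyl group might, and is removable later without acid and without touching benzyl ethers.

Step 5
Reactants: 4 8-bromo-3,5,7,3',4'-penta-O-benzyl-(−)-epicatechin; 6 2-(allyloxy)-4-(benzyloxy)benzaldehyde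
Product: 8 [2-(allyloxy)-4-(benzyloxy)phenyl](penta-O-benzylepicatechin-8-yl)methanol (either carbinol epimer), via 8-lithio-penta-O-benzylepicatechin 7 (not isolated)
Conditions: n-BuLi (1.05 equiv), THF, −78 °C; 6, −78 °C; AcOH, −78 °C to rt
Reagents that add atoms: none
Why: Bromine–lithium exchange followed by 1,2-addition of the aryllithium to the aldehyde forms the C4–C8(D) bond, and the new carbinol centre may form as either epimer because it is flattened again in step 9.

Step 6
Reactants: 8 [2-(allyloxy)-4-(benzyloxy)phenyl](penta-O-benzylepicatechin-8-yl)methanol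
Product: 9 [4-(benzyloxy)-2-hydroxyphenyl](penta-O-benzylepicatechin-8-yl)methanol (either carbinol epimer)
Conditions: Pd(PPh3)4 (5 mol %), morpholine, THF, rt; chromatography on Et3N-washed silica
Reagents that add atoms: none
Why: Tsuji–Trost deallylation, in which zerovalent palladium ionises only the allyl aryl ether and morpholine captures the π-allyl fragment, so the acid-sensitive benzhydrol and all benzyl ethers see only a neutral to weakly basic medium.

Step 7
Reactants: 10 1-(benzyloxy)-4-ethynylbenzene; 11 benzyl(chloro)dimethylsilane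
Product: 13 benzyl{[4-(benzyloxy)phenyl]ethynyl}dimethylsilane, via lithium acetylide 12 (not isolated)
Conditions: n-BuLi, THF, −78 °C; 11, −78 °C to rt
Reagents that add atoms: none
Why: Deprotonation of the terminal alkyne and nucleophilic substitution at silicon by the acetylide, a standard C-silylation.

Step 8
Reactants: 13 benzyl{[4-(benzyloxy)phenyl]ethynyl}dimethylsilane
Product: 15 (Z)-benzyl{2-[4-(benzyloxy)phenyl]ethenyl}dimethylsilane, via alkenylalane 14 (not isolated)
Conditions: i-Bu2AlH, N-methylpyrrolidine, toluene/heptane, 55 °C; H2O, 0 °C; aq potassium sodium tartrate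
Reagents that add atoms: none
Why: Hydroalumination–protonolysis: H and Al add syn with aluminium on the silicon-bearing carbon, the amine donor blocks the isomerisation of the adduct, and protonolysis of the C–Al bond with retention leaves aryl and silyl cis.

Step 9
Reactants: 9 [4-(benzyloxy)-2-hydroxyphenyl](penta-O-benzylepicatechin-8-yl)methanol; 15 (Z)-benzyl{2-[4-(benzyloxy)phenyl]ethenyl}dimethylsilane
Product: 17 (2R,3R,4R)-hepta-O-benzyl-3-deoxy-3-[benzyl(dimethyl)silyl]epiguibourtinidol-(4β→8)-epicatechin, via (E)-ortho-quinone methide 16 (not isolated)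
Conditions: 3,3'-bis(2,4,6-triisopropylphenyl)-1,1'-binaphthyl-2,2'-diyl hydrogen phosphate (10 mol %; the enantiomer that gives (2R,3R,4R)-17), 15 (2 equiv), 4 Å MS, toluene, 0 °C, slow addition of 9
Reagents that add atoms: none
Why: Proposed new method: the phosphoric acid protonates the doubly benzylic hydroxyl of 9, water leaves with help from the oxygen donors of rings A and D, and the phenol proton passes to the phosphate, which stays hydrogen-bonded to the carbonyl oxygen of the (E)-ortho-quinone methide 16; the alkene of 15 then adds across O1=C8a–C4a=C4 in a concerted but asynchronous inverse-demand oxa-[4+2], its silicon-bearing carbon bonding to C4 a little ahead of O1 to the benzylic carbon. The closest known reaction type is the chiral-phosphoric-acid-catalysed [4+2] of in situ formed aryl ortho-quinone methides with styrenes, which has not been tried on a β-silylstyrene or on a Z alkene and which normally runs endo to 2,4-cis chromans. Ring C closes by intermolecular cycloaddition, four ring atoms (O1, C8a, C4a, C4) coming from 16 and two (C2, C3) from 15, with no separate cyclisation event. Regiochemistry is doubly secured, since the partial positive charge at C2 is carried both by the 4-benzyloxyphenyl group and by hyperconjugation with the C3–Si bond, and chemoselectivity is built in because ring A holds the only free phenol. C2 and C3 take their cis relation from the Z alkene by suprafacial addition, and C4 becomes trans to both through the exo mode, favoured because the endo mode would wedge SiMe2Bn between ring D and the underside of ring A whereas exo places it next to the methide hydrogen. The absolute sense (4R, hence 2R,3R) depends on which face of 16 is attacked and is to be set by the 2,4,6-triisopropylphenyl pocket of the acid acting in concert with the twisted, enantiopure epicatechin substituent, while sieves, a weak acid and 0 °C are chosen to keep protodesilylation and loss of silicon from an open cation in check.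

Step 10
Reactants: 17 (2R,3R,4R)-hepta-O-benzyl-3-deoxy-3-[benzyl(dimethyl)silyl]epiguibourtinidol-(4β→8)-epicatechin
Product: 19 hepta-O-benzyl-epiguibourtinidol-(4β→8)-epicatechin (2R,3R,4R; upper 3-OH free), via C3 dimethylsilanol 18 (not isolated)
Conditions: TBAF·3H2O, THF, 0 °C; then 30% H2O2, KHCO3, MeOH, 0 to 40 °C
Reagents that add atoms: hydrogen peroxide, OO
Why: Tamao–Fleming oxidation: fluoride removes the benzyl group from silicon, hydroperoxide adds to the silanol and C3 migrates from silicon to oxygen with retention, so the hydroxyl takes the α position held by silicon, while in the half-chair that keeps ring B equatorial the C3–Si bond is axial and gauche to C2–O1, an alignment that disfavours β-elimination of the ring oxygen.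

Step 11
Reactants: 19 hepta-O-benzyl-epiguibourtinidol-(4β→8)-epicatechin
Product: 20 epiguibourtinidol-(4β→8)-epicatechin (CNP0118995.2)
Conditions: H2 (1 atm), Pd(OH)2/C, THF/MeOH, rt
Reagents that add atoms: none
Why: Catalytic hydrogenolysis of the six aryl benzyl ethers and the one alkyl benzyl ether, a standard end game for benzylated proanthocyanidins that leaves the C4–C8(D) bond, both pyran rings and all five stereocentres untouched.

Compound list
1 | (−)-epicatechin, (2R,3R) | Oc1cc(O)c2c(c1)O[C@H](c1ccc(O)c(O)c1)[C@H](O)C2 | starting material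
2 | 5,7,3',4'-tetra-O-benzyl-(−)-epicatechin, (2R,3R), 3-OH free | c1ccccc1COc1cc(OCc2ccccc2)c2c(c1)O[C@H](c1ccc(OCc3ccccc3)c(OCc3ccccc3)c1)[C@H](O)C2 | intermediate
3 | 3,5,7,3',4'-penta-O-benzyl-(−)-epicatechin, (2R,3R) | c1ccccc1COc1cc(OCc2ccccc2)c2c(c1)O[C@H](c1ccc(OCc3ccccc3)c(OCc3ccccc3)c1)[C@H](OCc1ccccc1)C2 | intermediate
4 | 8-bromo-3,5,7,3',4'-penta-O-benzyl-(−)-epicatechin | Brc1c(OCc3ccccc3)cc(OCc3ccccc3)c2c1O[C@H](c1ccc(OCc3ccccc3)c(OCc3ccccc3)c1)[C@H](OCc1ccccc1)C2 | intermediate
5 | 4-(benzyloxy)-2-hydroxybenzaldehyde | O=Cc1ccc(OCc2ccccc2)cc1O | starting material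
6 | 2-(allyloxy)-4-(benzyloxy)benzaldehyde | O=Cc1ccc(OCc2ccccc2)cc1OCC=C | intermediate
7 | 8-lithio-3,5,7,3',4'-penta-O-benzylepicatechin | [Li]c1c(OCc3ccccc3)cc(OCc3ccccc3)c2c1O[C@H](c1ccc(OCc3ccccc3)c(OCc3ccccc3)c1)[C@H](OCc1ccccc1)C2 | intermediate
8 | [2-(allyloxy)-4-(benzyloxy)phenyl](penta-O-benzylepicatechin-8-yl)methanol, carbinol centre undefined | OC(c1ccc(OCc5ccccc5)cc1OCC=C)c1c(OCc5ccccc5)cc(OCc5ccccc5)c2c1O[C@H](c1ccc(OCc5ccccc5)c(OCc5ccccc5)c1)[C@H](OCc5ccccc5)C2 | intermediate
9 | [4-(benzyloxy)-2-hydroxyphenyl](penta-O-benzylepicatechin-8-yl)methanol, carbinol centre undefined | OC(c1ccc(OCc5ccccc5)cc1O)c1c(OCc5ccccc5)cc(OCc5ccccc5)c2c1O[C@H](c1ccc(OCc5ccccc5)c(OCc5ccccc5)c1)[C@H](OCc5ccccc5)C2 | intermediate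
10 | 1-(benzyloxy)-4-ethynylbenzene | C#Cc1ccc(OCc2ccccc2)cc1 | starting material
11 | benzyl(chloro)dimethylsilane | C[Si](C)(Cl)Cc1ccccc1 | starting material
12 | lithium [4-(benzyloxy)phenyl]acetylide | [Li]C#Cc1ccc(OCc2ccccc2)cc1 | intermediate
13 | benzyl{[4-(benzyloxy)phenyl]ethynyl}dimethylsilane | C[Si](C)(Cc1ccccc1)C#Cc1ccc(OCc2ccccc2)cc1 | intermediate
14 | (Z)-{1-[benzyl(dimethyl)silyl]-2-[4-(benzyloxy)phenyl]ethenyl}diisobutylalane (aryl and silyl cis) | C[Si](C)(Cc1ccccc1)/C([Al](CC(C)C)CC(C)C)=C\c1ccc(OCc2ccccc2)cc1 | intermediate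
15 | (Z)-benzyl{2-[4-(benzyloxy)phenyl]ethenyl}dimethylsilane | C[Si](C)(Cc1ccccc1)/C=C\c1ccc(OCc2ccccc2)cc1 | intermediate
16 | (6E)-3-(benzyloxy)-6-[(penta-O-benzylepicatechin-8-yl)methylidene]cyclohexa-2,4-dien-1-one | O=C1C=C(OCc5ccccc5)C=C/C1=C\c1c(OCc5ccccc5)cc(OCc5ccccc5)c2c1O[C@H](c1ccc(OCc5ccccc5)c(OCc5ccccc5)c1)[C@H](OCc5ccccc5)C2 | intermediate
17 | (2R,3R,4R)-hepta-O-benzyl-3-deoxy-3-[benzyl(dimethyl)silyl]epiguibourtinidol-(4β→8)-epicatechin (2,3-cis, 3,4-trans) | c5ccccc5COc1ccc([C@H]2Oc3cc(OCc5ccccc5)ccc3[C@H](c3c(OCc5ccccc5)cc(OCc5ccccc5)c4c3O[C@H](c3ccc(OCc5ccccc5)c(OCc5ccccc5)c3)[C@H](OCc5ccccc5)C4)[C@H]2[Si](C)(C)Cc5ccccc5)cc1 | intermediate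
18 | the same dimer with hydroxy(dimethyl)silyl at upper C3 | c5ccccc5COc1ccc([C@H]2Oc3cc(OCc5ccccc5)ccc3[C@H](c3c(OCc5ccccc5)cc(OCc5ccccc5)c4c3O[C@H](c3ccc(OCc5ccccc5)c(OCc5ccccc5)c3)[C@H](OCc5ccccc5)C4)[C@H]2[Si](C)(C)O)cc1 | intermediate
19 | hepta-O-benzyl-epiguibourtinidol-(4β→8)-epicatechin, (2R,3R,4R), upper 3-OH free | c5ccccc5COc1ccc([C@H]2Oc3cc(OCc5ccccc5)ccc3[C@H](c3c(OCc5ccccc5)cc(OCc5ccccc5)c4c3O[C@H](c3ccc(OCc5ccccc5)c(OCc5ccccc5)c3)[C@H](OCc5ccccc5)C4)[C@H]2O)cc1 | intermediate
20 | epiguibourtinidol-(4β→8)-epicatechin, upper unit (2R,3R,4R), lower unit (2R,3R) | Oc1ccc([C@H]2Oc3cc(O)ccc3[C@H](c3c(O)cc(O)c4c3O[C@H](c3ccc(O)c(O)c3)[C@H](O)C4)[C@H]2O)cc1 | target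

Total step count: 11. Longest linear sequence: 8 steps (1, 2, 3, 5, 6, 9, 10, 11).

Steps most likely to fail

1. Step 9.
- The donor-rich quinone methide is a weak electrophile and the Z styrene is twisted out of conjugation. The union may therefore be slow enough for self-condensation of the quinone methide to take over.
- If bond formation becomes stepwise, silicon may be lost from the open β-silyl cation, or the C2–C3 bond may rotate before O1–C2 closes.
- Endo/exo and facial selectivity may leak.
- The fallback uses known chemistry throughout, sets out from 3 and returns at 19. It makes the interflavan bond by the classical capture of a flavan-4-yl cation. 2,4-Dihydroxybenzaldehyde and 2-hydroxy-1-(4-hydroxyphenyl)ethanone are condensed in HCl-saturated EtOAc to 3,7,4'-trihydroxyflavylium chloride F1. Hydrogenation over PtO2 in EtOH delivers hydrogen to one face of the heterocycle and should give the racemic 2,3-cis-flavan-3-ol, (±)-epiguibourtinidol F2. BnBr/K2CO3 in DMF then gives (±)-7,4'-di-O-benzylepiguibourtinidol F3. DDQ with 2-ethoxyethanol in CH2Cl2 oxidises C4, and the alcohol enters trans to the C3 hydroxyl to give (±)-7,4'-di-O-benzyl-4-(2-ethoxyethoxy)epiguibourtinidol F4. Catalytic TMSOTf (CH2Cl2, −78 °C) ionises F4 in the presence of an excess of 3, whose C8(D) attacks the cation anti to the axial C3 hydroxyl. The (2R,3R) antipode gives 19 and the (2S,3S) antipode gives the diastereomeric hepta-O-benzyl ent-epiguibourtinidol-(4α→8)-epicatechin F5. Because 3 is enantiopure, the two are separable by chromatography.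

2. Step 10.
- Fluoride attack at silicon may trigger β-elimination of the ring oxygen, opening ring C, in competition with loss of the benzyl group.
- Oxidation at the hindered secondary centre may be sluggish.
- The fallback sets out from 10 and 9 and returns at 19. It carries a silicon group that already bears oxygen through the cycloaddition, so no fluoride is needed afterwards. Trans-hydrosilylation of 10 with pentamethyldisiloxane ([RuCl2(p-cymene)]2, CH2Cl2, 40 °C) gives (Z)-1-{2-[4-(benzyloxy)phenyl]ethenyl}-1,1,3,3,3-pentamethyldisiloxane F6. Reaction of F6 with 9 under the conditions of step 9 gives the hepta-O-benzyl dimer with a pentamethyldisiloxanyl group at upper C3, F7. Fluoride-free Tamao oxidation (30% H2O2, KHCO3, THF/MeOH, 40 °C) then converts C3–Si into C3–OH with retention.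

3. Step 5.
- Addition of the doubly ortho-substituted aryllithium to the electron-rich aldehyde may be slow. Proton transfer from benzylic or allylic ether CH2 groups could then quench the organolithium first.
- The fallback sets out from 4 (through 7) and returns at 9. It reverses the polarity of the two halves and needs no phenol protecting group. Compound 7 is trapped with DMF to give 3,5,7,3',4'-penta-O-benzylepicatechin-8-carbaldehyde F8. 3-(Benzyloxy)phenol is turned into its bromomagnesium phenoxide with EtMgBr in toluene/CH2Cl2. It adds to F8 through a six-membered magnesium chelate (ortho-specific hydroxyalkylation of magnesium phenoxides) at the less hindered ortho carbon, para to the benzyloxy group, giving 9 directly.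

Further compounds
F1 | step 9 | 3,7,4'-trihydroxyflavylium chloride | [Cl-].Oc1ccc(cc1)-c1[o+]c2cc(O)ccc2cc1O
F2 | step 9 | (±)-epiguibourtinidol, 2,3-cis, racemic, (2R,3R) antipode drawn | Oc1ccc([C@H]2Oc3cc(O)ccc3C[C@H]2O)cc1
F3 | step 9 | (±)-7,4'-di-O-benzylepiguibourtinidol, racemic, (2R,3R) antipode drawn | c5ccccc5COc1ccc([C@H]2Oc3cc(OCc5ccccc5)ccc3C[C@H]2O)cc1
F4 | step 9 | (±)-7,4'-di-O-benzyl-4-(2-ethoxyethoxy)epiguibourtinidol, 2,3-cis-3,4-trans, racemic, 4β antipode of the (2R) series drawn | c5ccccc5COc1ccc([C@H]2Oc3cc(OCc5ccccc5)ccc3[C@H](OCCOCC)[C@H]2O)cc1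
F5 | step 9 | hepta-O-benzyl ent-epiguibourtinidol-(4α→8)-epicatechin, upper unit (2S,3S,4S) | c5ccccc5COc1ccc([C@@H]2Oc3cc(OCc5ccccc5)ccc3[C@@H](c3c(OCc5ccccc5)cc(OCc5ccccc5)c4c3O[C@H](c3ccc(OCc5ccccc5)c(OCc5ccccc5)c3)[C@H](OCc5ccccc5)C4)[C@@H]2O)cc1
F6 | step 10 | (Z)-1-{2-[4-(benzyloxy)phenyl]ethenyl}-1,1,3,3,3-pentamethyldisiloxane | C[Si](C)(C)O[Si](C)(C)/C=C\c1ccc(OCc2ccccc2)cc1
F7 | step 10 | (2R,3R,4R)-hepta-O-benzyl-3-deoxy-3-(pentamethyldisiloxanyl)epiguibourtinidol-(4β→8)-epicatechin | c5ccccc5COc1ccc([C@H]2Oc3cc(OCc5ccccc5)ccc3[C@H](c3c(OCc5ccccc5)cc(OCc5ccccc5)c4c3O[C@H](c3ccc(OCc5ccccc5)c(OCc5ccccc5)c3)[C@H](OCc5ccccc5)C4)[C@H]2[Si](C)(C)O[Si](C)(C)C)cc1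
F8 | step 5 | 3,5,7,3',4'-penta-O-benzylepicatechin-8-carbaldehyde | O=Cc1c(OCc3ccccc3)cc(OCc3ccccc3)c2c1O[C@H](c1ccc(OCc3ccccc3)c(OCc3ccccc3)c1)[C@H](OCc1ccccc1)C2
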